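## The problem

The target is a biflavonoid. A (2S)-5,7,3′,4′-tetrahydroxyflavanone is bonded through C5′ of its catechol ring B to C8 of a 5,7,4′-trihydroxyflavone, so that two benzopyranone bicycles and a 4-hydroxyphenyl ring hang on one central catechol ring. The bond between the two flavonoid halves is the skeletal difficulty: flavone C8 lies between the oxygen on C7 and the ring oxygen on C8a, and catechol C5′ is ortho to the C4′ oxygen, so a cross-coupling would have to join a doubly ortho-oxygenated, electron-rich carbon to an ortho-oxygenated one. There is a single stereocentre, flavanone C2 (S, read from the SMILES string). Nothing else in the molecule is stereogenic, so no substrate control exists and the configuration must come from a chiral catalyst or reagent. That centre is labile: base or strong acid opens the flavanone to the 2′-hydroxychalcone by retro-oxa-Michael reaction and recloses it as the racemate, so C2 should be made late and see only neutral conditions afterwards. Seven phenols, among them an oxidation-prone catechol, must be masked by groups that leave without acid, base or Lewis acid, and the flavone C2=C3 bond, both C4 carbonyls and the benzylic C2–O1 bond of the flavanone must survive the unmasking. The enabling feature is flavone ring A: a benzene ring with oxygens on C5, C7 and C8a and the catechol ring on C8. A 3-alkoxy vinylketene (C8a, C4a, C5 with its oxygen, C6) and an aryl ynol ether (C8 with the aryl group, C7 with its oxygen) give exactly this pattern on benzannulation, so the hindered aryl–aryl bond can exist from the start as an aryl–alkyne bond and ring A can be grown around it.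

## Retrosynthesis

**Target 31 from heptabenzyl ether 30.** Seven O–benzyl bonds are cut. Benzyl is preferred to methyl (cleavage needs boron or aluminium halides that open the flavanone) and to silyl or acetal groups (fluoride or acid), because hydrogenolysis is neutral. Precursor 30 has the full skeleton and the stereocentre. The forward step must spare the flavone alkene, the ketones and the benzylic C2–O1 bond.

**30 from boronic acid 25 and chromone 29.** The flavanone C2–C1′ bond is cut. The neighbouring cut, O1–C2 (cyclisation of a 2′-hydroxychalcone), relies on asymmetric oxa-Michael additions that are less general for unactivated chalcones. Conjugate arylation of a chromone creates C2 in the C–C bond-forming event under catalyst control, and it does so on the finished biaryl. The precursors are achiral. The forward reaction must discriminate the two faces of 29, overcome the low electrophilicity of a 5,7-dialkoxychromone and run without base. The boron of 25 has two free ortho positions, which helps transmetalation.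

**29 from acetophenone 27 and 2′,4′,6′-trihydroxyacetophenone 26.** O1–C2 and C2–C3 of the chromone are cut; the one carbon comes from a formamide acetal through enaminone 28. Chelation of one hydroxyl in 26 allows selective dibenzylation to 27.

**25 from pinacol boronate 24 and bromide 23.** The C–B bond is traced to a C–Br bond. A bromide is inert to everything earlier (amide base, heat, magnesium salts, fluoride) and is converted only when the nucleophile is needed.

**23 from silyl ether 21.** The C7 O–benzyl bond replaces an O–silyl bond so that the final deprotection is a single operation. The exchange is placed at the flavone stage, where no free phenol competes and no stereocentre exists yet.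

**21 from carbinol 19, hence aldehyde 16 and alkyne 17.** Flavone O1–C2 (cyclisation of ynone 20) and C3–C4 (acetylide addition) are cut. The neighbouring route through an ortho-hydroxyacetophenone and Baker–Venkataraman rearrangement would need an acetyl group on C4a of phenol 14. Fries rearrangement or Friedel–Crafts acetylation would require Lewis acids that cleave aryl benzyl and silyl ethers and could also attack C6 between the two ethers. The ynone route needs only a formyl group. Precursor 17 is commercial. The forward steps must add to a phenoxide-deactivated aldehyde and close 6-endo, not 5-exo.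

**16 from phenol 14.** The C4a–CHO bond is cut. Magnesium phenoxide-templated formylation reacts only ortho to the free hydroxyl, and only one such position (C4a) is open.

**14 from siloxyalkyne 7 and cyclobutenone 9 (key disconnection).** Bonds C8–C8a and C6–C7 are cut and ring A is taken apart. Compared with a cross-coupling at C8, this removes the hindered biaryl coupling altogether and leaves two small fragments. The three ring-A oxygens emerge differentiated: free hydroxyl on C8a for ring closure, silyl ether on C7, benzyl ether on C5. The forward reaction requires 9 to open to vinylketene 10 and the [2+2] step to follow the polarisation of the ynol ether.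

**7 from alkyne 4, aldehyde 3, catechol 2 and 5-bromo-2-hydroxy-3-methoxybenzaldehyde 1; 9 from 3-ethoxycyclobutenone 8.** The ynol oxygen, the alkyne carbon and the benzyl groups are removed in turn. In 1 the formyl carbon is ortho to the oxygen that becomes O4′ and the bromine is para to it, which is the relation between the biaryl carbon C5′ and the flavanone-bearing carbon C1′. Cyclobutenone 9 comes from commercial 8 by exchange of the alkoxy group.

## Roads not taken

**Alternative 1:** The flavone C2=C3 bond is cut. On heating, the ylide carbon of acylmethylenephosphorane A1 would attack the neighbouring 4-(benzyloxy)benzoate carbonyl (intramolecular ester Wittig) and give flavone A2, whose dioxolane would later serve as the aldehyde for a chalcone-based flavanone.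
- Merits: the ring closure is thermal and free of acid and base, and it avoids the sensitive carbinol 19 of the chosen route. In that respect it is the cleaner closure of ring C.
- Weak points: the ester to be olefinated sits on a phenol oxygen flanked by the catechol ring. A1 needs a biaryl ortho-hydroxyacetophenone, then α-bromination (which competes with bromination of the electron-rich ring A), phosphonium salt formation and aroylation. The biaryl bond at C8 must still be made by cross-coupling between two oxygens. The flavanone would come from an asymmetric chalcone cyclisation.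
- Comparison: the chosen plan has a less elegant ring-C closure (steps 8 and 9). It sets against this a biaryl that is never made by coupling and a C2 stereocentre set by catalytic C–C bond formation.

**Alternative 2:** The flavanone C4–C4a bond is cut. The mixed anhydride of (S)-acid A3 would acylate an ortho carbon of its symmetric 3,5-bis(benzyloxy)phenoxy ring (intramolecular Friedel–Crafts acylation) and give protected flavanone A4 without touching C2.
- Merits: both ortho positions are equivalent, and C2 would be set earlier by stoichiometric steps (asymmetric reduction, Mitsunobu etherification). That stereocontrol is at least as predictable as the catalytic arylation of step 15, which has no counterpart on so large a boronic acid.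
- Weak points: in A3 the aryloxy group is β to the activated acyl group and benzylic, so elimination to a cinnamate or ionisation threatens the stereocentre. This forces carbonate protection of the catechol, a second, base-labile protecting-group class. Etherification at a benzylic alcohol can leak through ion pairs. The whole flavone–catechol biaryl must exist before the chain is built.
- Comparison: the chosen plan offers one step from 25 and 29 to 30, one protecting-group class and no acid on a C2-bearing intermediate.

**Alternative 3:** Flavone C3–C4 and O1–C2 are cut. Trivalent rhodium would insert into the formyl C–H bond of biaryl salicylaldehyde A5, the aroyl sulfoxonium ylide A6 would deliver the acylmethyl unit, and cyclodehydration would give flavone A7.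
- Merits: one step from aldehyde to flavone, against two operations (steps 8 and 9) in the chosen route, and no carbinol. For ring C this is the better closure.
- Weak points: A5 is itself a product of cross-coupling at the hindered carbon between two oxygens. A cationic rhodium–silver system at high temperature meets six benzyl ethers. The chloride is harder to borylate than a bromide.
- Comparison: the chosen route passes through aldehyde 16, the silyl analogue of A5, so this annulation is kept as the fallback for step 8. What the chosen plan adds is access to that aldehyde without a biaryl coupling (steps 6 and 7).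

Key step: step 6

Assumption: the sense of induction of the rhodium–bisphosphine catalyst in step 15 is taken from simple chromones; if the 2R flavanone predominated, the antipodal ligand would be used.

## Steps

Step 1
Reactants: 1 5-bromo-2-hydroxy-3-methoxybenzaldehyde
Product: 2 5-bromo-2,3-dihydroxybenzaldehyde
Conditions: BBr3, CH2Cl2, −78 °C to rt; then H2O
Reagents that add atoms: none
Why: Lewis-acid cleavage of an aryl methyl ether; bromide attacks the methyl group of the boron-complexed ether and the borate hydrolyses on work-up, while the aldehyde and aryl bromide are untouched.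

Step 2
Reactants: 2 5-bromo-2,3-dihydroxybenzaldehyde
Product: 3 2,3-bis(benzyloxy)-5-bromobenzaldehyde
Conditions: BnBr, K2CO3, DMF, 60 °C
Reagents that add atoms: benzyl bromide, BrCc1ccccc1
Why: Williamson etherification; at 60 °C in DMF the chelated 2-hydroxyl is alkylated as well, and benzyl is the group removed by hydrogenolysis at the end.

Step 3
Reactants: 3 2,3-bis(benzyloxy)-5-bromobenzaldehyde
Product: 4 1,2-bis(benzyloxy)-5-bromo-3-ethynylbenzene
Conditions: dimethyl (1-diazo-2-oxopropyl)phosphonate, K2CO3, MeOH/THF, 0 °C to rt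
Reagents that add atoms: dimethyl (1-diazo-2-oxopropyl)phosphonate, CC(=O)C(=[N+]=[N-])P(=O)(OC)OC
Why: Seyferth–Gilbert homologation in the Ohira–Bestmann form; the non-enolisable aryl aldehyde is converted through a diazoalkene and 1,2-hydrogen shift of the alkylidene carbene into the terminal alkyne under mild base that spares the bromide and the benzyl ethers.

Step 4
Reactants: 4 1,2-bis(benzyloxy)-5-bromo-3-ethynylbenzene
Product: 7 {[2,3-bis(benzyloxy)-5-bromophenyl]ethynyl}oxy(triisopropyl)silane, via lithium acetylide 5 (not isolated), via lithium ynolate 6 (not isolated)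
Conditions: LiN(SiMe3)2, t-BuOOH, THF, −78 to 0 °C; then i-Pr3SiOTf, −78 °C to rt
Reagents that add atoms: tert-butyl hydroperoxide, CC(C)(C)OO; triisopropylsilyl trifluoromethanesulfonate, CC(C)[Si](OS(=O)(=O)C(F)(F)F)(C(C)C)C(C)C
Why: Oxidation of a lithium acetylide by lithium tert-butyl peroxide transfers oxygen to the acetylide carbon to give ynolate 6, which the silyl triflate traps on oxygen. The amide base deprotonates the alkyne without bromine–lithium exchange, and the bulky silyl group makes the ynol ether isolable.

Step 5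
Reactants: 8 3-ethoxycyclobut-2-en-1-one
Product: 9 3-(benzyloxy)cyclobut-2-en-1-one
Conditions: BnOH, PPTS (cat.), PhMe, 45 °C, reduced pressure (removal of EtOH)
Reagents that add atoms: benzyl alcohol, OCc1ccccc1
Why: Acid-catalysed vinylogous transesterification (addition of benzyl alcohol to C3 of the activated enone, loss of ethanol), driven by removal of the more volatile alcohol.

Step 6
Reactants: 7 {[2,3-bis(benzyloxy)-5-bromophenyl]ethynyl}oxy(triisopropyl)silane; 9 3-(benzyloxy)cyclobut-2-en-1-one
Product: 14 2-[2,3-bis(benzyloxy)-5-bromophenyl]-5-(benzyloxy)-3-[(triisopropylsilyl)oxy]phenol, via vinylketene 10 (not isolated), via vinylcyclobutenone 11 (not isolated), via dienylketene 12 (not isolated), via cyclohexadienone 13 (not isolated)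
Conditions: 9 (2 equiv, slow addition), PhMe, 110 °C, sealed tube
Reagents that add atoms: none
Why: On heating, 9 undergoes four-electron electrocyclic opening to vinylketene 10, whose ketene C=C bond adds in a [2+2] sense to the electron-rich alkyne 7 to give vinylcyclobutenone 11; 11 opens again (four-electron, reversible) to dienylketene 12, which closes by six-electron electrocyclisation to cyclohexadienone 13 and tautomerises to phenol 14. The closest known reaction type is the Danheiser benzannulation of cyclobutenones with siloxyalkynes to resorcinol monosilyl ethers; pairing a 3-alkoxycyclobutenone with an ortho-substituted aryl ynol ether is an untested combination within that class, supported by the fact that 11, like the corresponding intermediate of every siloxyalkyne benzannulation, is itself a 3-oxygenated cyclobutenone that opens under these conditions. Flavone ring A is closed as a six-membered carbocycle by the disrotatory closure of 12 (bond C8a–C4a), after the [2+2] step has made the two new skeletal bonds C8–C8a and C6–C7. No stereocentre remains, because the sp3 carbon of 11 is lost on ring opening. The selectivity needed is the regiochemistry of the [2+2] step, secured by the polarisation of the ynol ether: its aryl-bearing carbon is the nucleophilic one and bonds to the ketene carbonyl carbon, so the aryl group ends up on C8 next to the new hydroxyl on C8a and the silyloxy group on C7. Only the isomer of 12 with ketene and vinyl group cis can cyclise, and reversible opening of 11 feeds it. Slow addition of 9 keeps the ketene concentration low against dimerisation, and the bulky silyl group suppresses the 1,3-silyl shift of 7 to a silylketene.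

Step 7
Reactants: 14 2-[2,3-bis(benzyloxy)-5-bromophenyl]-5-(benzyloxy)-3-[(triisopropylsilyl)oxy]phenol
Product: 16 3-[2,3-bis(benzyloxy)-5-bromophenyl]-6-(benzyloxy)-2-hydroxy-4-[(triisopropylsilyl)oxy]benzaldehyde, via salicyl alcohol 15 (not isolated)
Conditions: MgCl2, Et3N, (CH2O)n, MeCN, reflux; aq. HCl work-up
Reagents that add atoms: paraformaldehyde (as formaldehyde), C=O
Why: Magnesium-mediated ortho-formylation of a phenol; the magnesium phenoxide delivers formaldehyde to the only free ortho carbon (C4a) to give 15, whose magnesium alkoxide is oxidised by hydride transfer to a second formaldehyde. No Lewis acid able to cleave benzyl or silyl ethers is present, and C6 between the two ethers is not attacked.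

Step 8
Reactants: 16 3-[2,3-bis(benzyloxy)-5-bromophenyl]-6-(benzyloxy)-2-hydroxy-4-[(triisopropylsilyl)oxy]benzaldehyde; 17 1-(benzyloxy)-4-ethynylbenzene
Product: 19 6-[2,3-bis(benzyloxy)-5-bromophenyl]-3-(benzyloxy)-2-{3-[4-(benzyloxy)phenyl]-1-hydroxyprop-2-yn-1-yl}-5-[(triisopropylsilyl)oxy]phenol (racemic), via lithium acetylide 18 (not isolated)
Conditions: 17 (3.2 equiv), n-BuLi (3.0 equiv), THF, −78 °C; then 16, −78 to 0 °C; pH 7 buffer
Reagents that add atoms: none
Why: 1,2-Addition of a lithium acetylide to an aldehyde; the first equivalent deprotonates the phenol, lithium chelation between phenoxide and formyl oxygen keeps the carbonyl reactive, and the slight deficit of n-BuLi leaves no alkyllithium to exchange with the aryl bromide. The new carbinol centre is racemic and is destroyed in step 9.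

Step 9
Reactants: 19 6-[2,3-bis(benzyloxy)-5-bromophenyl]-3-(benzyloxy)-2-{3-[4-(benzyloxy)phenyl]-1-hydroxyprop-2-yn-1-yl}-5-[(triisopropylsilyl)oxy]phenol
Product: 21 8-[2,3-bis(benzyloxy)-5-bromophenyl]-5-(benzyloxy)-2-[4-(benzyloxy)phenyl]-7-[(triisopropylsilyl)oxy]-4H-chromen-4-one, via ynone 20 (not isolated)
Conditions: MnO2, CH2Cl2, rt; filter, concentrate; then Et2NH, EtOH, rt
Reagents that add atoms: none
Why: MnO2 oxidises only the propargylic–benzylic alcohol. Diethylamine then adds to ynone 20 to give a β-amino enone that the ortho phenol displaces by addition–elimination, which enforces 6-endo closure to the flavone and not 5-exo closure to an aurone.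

Step 10
Reactants: 21 8-[2,3-bis(benzyloxy)-5-bromophenyl]-5-(benzyloxy)-2-[4-(benzyloxy)phenyl]-7-[(triisopropylsilyl)oxy]-4H-chromen-4-one
Product: 23 8-[2,3-bis(benzyloxy)-5-bromophenyl]-5,7-bis(benzyloxy)-2-[4-(benzyloxy)phenyl]-4H-chromen-4-one, via cesium phenoxide 22 (not isolated)
Conditions: CsF, BnBr, DMF, rt
Reagents that add atoms: benzyl bromide, BrCc1ccccc1
Why: Fluoride cleaves the aryl silyl ether to phenoxide 22, which is benzylated in the same flask (desilylative Williamson etherification); no other free phenol is present at this stage.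

Step 11
Reactants: 23 8-[2,3-bis(benzyloxy)-5-bromophenyl]-5,7-bis(benzyloxy)-2-[4-(benzyloxy)phenyl]-4H-chromen-4-one
Product: 24 5,7-bis(benzyloxy)-2-[4-(benzyloxy)phenyl]-8-[2,3-bis(benzyloxy)-5-(4,4,5,5-tetramethyl-1,3,2-dioxaborolan-2-yl)phenyl]-4H-chromen-4-one
Conditions: B2pin2, PdCl2(dppf) (cat.), KOAc, 1,4-dioxane, 90 °C
Reagents that add atoms: bis(pinacolato)diboron, CC1(C)OB(OC1(C)C)B1OC(C)(C)C(C)(C)O1
Why: Miyaura borylation; zerovalent palladium adds to the unhindered aryl bromide, acetate-assisted transmetalation with the diboron and reductive elimination give the boronate, and the flavone is inert to these conditions.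

Step 12
Reactants: 24 5,7-bis(benzyloxy)-2-[4-(benzyloxy)phenyl]-8-[2,3-bis(benzyloxy)-5-(4,4,5,5-tetramethyl-1,3,2-dioxaborolan-2-yl)phenyl]-4H-chromen-4-one
Product: 25 {3,4-bis(benzyloxy)-5-[5,7-bis(benzyloxy)-2-(4-(benzyloxy)phenyl)-4-oxo-4H-chromen-8-yl]phenyl}boronic acid
Conditions: NaIO4, NH4OAc, THF/acetone/H2O, rt
Reagents that add atoms: water, O
Why: Oxidative cleavage of a pinacol boronate; periodate destroys pinacol as hydrolysis releases it and pulls the equilibrium to the free boronic acid, which transmetalates to rhodium far faster than the ester.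

Step 13
Reactants: 26 1-(2,4,6-trihydroxyphenyl)ethan-1-one
Product: 27 1-[2,4-bis(benzyloxy)-6-hydroxyphenyl]ethan-1-one
Conditions: BnBr (2.1 equiv), K2CO3, DMF, rt
Reagents that add atoms: benzyl bromide, BrCc1ccccc1
Why: Williamson etherification that stops at the bis-ether, because the remaining hydroxyl is hydrogen-bonded to the acetyl carbonyl and much less nucleophilic.

Step 14
Reactants: 27 1-[2,4-bis(benzyloxy)-6-hydroxyphenyl]ethan-1-one
Product: 29 5,7-bis(benzyloxy)-4H-chromen-4-one, via enaminone 28 (not isolated)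
Conditions: Me2NCH(OMe)2, PhMe, 100 °C; concentrate; then aq. HCl, CH2Cl2, rt
Reagents that add atoms: N,N-dimethylformamide dimethyl acetal, COC(OC)N(C)C
Why: Enaminone route to chromones; condensation of the methyl ketone with the formamide acetal gives 28, and acid promotes attack of the phenol on the β-carbon with loss of dimethylamine to close the pyranone ring.

Step 15
Reactants: 25 {3,4-bis(benzyloxy)-5-[5,7-bis(benzyloxy)-2-(4-(benzyloxy)phenyl)-4-oxo-4H-chromen-8-yl]phenyl}boronic acid; 29 5,7-bis(benzyloxy)-4H-chromen-4-one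
Product: 30 (2S)-5,7-bis(benzyloxy)-2-{3,4-bis(benzyloxy)-5-[5,7-bis(benzyloxy)-2-(4-(benzyloxy)phenyl)-4-oxo-4H-chromen-8-yl]phenyl}-2,3-dihydro-4H-chromen-4-one
Conditions: 29 (3 equiv), [Rh(OH)(cod)]2 (cat.), (S)-MeO-F12-BIPHEP, PhMe/H2O, 50 °C
Reagents that add atoms: none
Why: Rhodium-catalysed asymmetric 1,4-addition of an arylboronic acid to a chromone (Hayashi–Miyaura type). The aryl–rhodium species carrying the electron-poor bisphosphine 2,2′-bis[bis(3,4,5-trifluorophenyl)phosphino]-6,6′-dimethoxybiphenyl inserts the chromone alkene from the Re face of C2, which gives 2S. Water protonates the rhodium enolate without added base, so retro-oxa-Michael opening is avoided.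

Step 16
Reactants: 30 (2S)-5,7-bis(benzyloxy)-2-{3,4-bis(benzyloxy)-5-[5,7-bis(benzyloxy)-2-(4-(benzyloxy)phenyl)-4-oxo-4H-chromen-8-yl]phenyl}-2,3-dihydro-4H-chromen-4-one
Product: 31 (2S)-2-{3,4-dihydroxy-5-[5,7-dihydroxy-2-(4-hydroxyphenyl)-4-oxo-4H-chromen-8-yl]phenyl}-5,7-dihydroxy-2,3-dihydro-4H-chromen-4-one
Conditions: H2 (1 atm), 10% Pd/C, THF/MeOH, rt, exclusion of air on work-up
Reagents that add atoms: none
Why: Catalytic hydrogenolysis of seven aryl benzyl ethers under neutral conditions; these cleave faster than the conjugated flavone alkene is saturated or the flavanone C2–O1 bond is cut, and neither acid nor base is present to epimerise C2.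

## Compound list

1 | 5-bromo-2-hydroxy-3-methoxybenzaldehyde | COc1cc(Br)cc(C=O)c1O | starting material
2 | 5-bromo-2,3-dihydroxybenzaldehyde | O=Cc1cc(Br)cc(O)c1O | intermediate
3 | 2,3-bis(benzyloxy)-5-bromobenzaldehyde | O=Cc1cc(Br)cc(OCc2ccccc2)c1OCc1ccccc1 | intermediate
4 | 1,2-bis(benzyloxy)-5-bromo-3-ethynylbenzene | C#Cc1cc(Br)cc(OCc2ccccc2)c1OCc1ccccc1 | intermediate
5 | lithium [2,3-bis(benzyloxy)-5-bromophenyl]acetylide | [Li]C#Cc1cc(Br)cc(OCc2ccccc2)c1OCc1ccccc1 | intermediate (not isolated)
6 | lithium 2-[2,3-bis(benzyloxy)-5-bromophenyl]ethynolate | [Li+].[O-]C#Cc1cc(Br)cc(OCc2ccccc2)c1OCc1ccccc1 | intermediate (not isolated)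
7 | {[2,3-bis(benzyloxy)-5-bromophenyl]ethynyl}oxy(triisopropyl)silane | CC(C)[Si](OC#Cc1cc(Br)cc(OCc2ccccc2)c1OCc1ccccc1)(C(C)C)C(C)C | intermediate
8 | 3-ethoxycyclobut-2-en-1-one | CCOC1=CC(=O)C1 | starting material
9 | 3-(benzyloxy)cyclobut-2-en-1-one | O=C1C=C(OCc2ccccc2)C1 | intermediate
10 | 3-(benzyloxy)buta-1,3-dien-1-one | C=C(OCc1ccccc1)C=C=O | intermediate (not isolated)
11 | 2-[2,3-bis(benzyloxy)-5-bromophenyl]-4-[1-(benzyloxy)ethenyl]-3-[(triisopropylsilyl)oxy]cyclobut-2-en-1-one (racemic) | O=C1C(c2cc(Br)cc(OCc3ccccc3)c2OCc2ccccc2)=C(O[Si](C(C)C)(C(C)C)C(C)C)C1C(=C)OCc1ccccc1 | intermediate (not isolated)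
12 | (3E)-2-[2,3-bis(benzyloxy)-5-bromophenyl]-5-(benzyloxy)-3-[(triisopropylsilyl)oxy]hexa-1,3,5-trien-1-one | O=C=C(c1cc(Br)cc(OCc2ccccc2)c1OCc1ccccc1)/C(O[Si](C(C)C)(C(C)C)C(C)C)=C\C(=C)OCc1ccccc1 | intermediate (not isolated)
13 | 2-[2,3-bis(benzyloxy)-5-bromophenyl]-5-(benzyloxy)-3-[(triisopropylsilyl)oxy]cyclohexa-2,4-dien-1-one | O=C1CC(OCc2ccccc2)=CC(O[Si](C(C)C)(C(C)C)C(C)C)=C1c1cc(Br)cc(OCc2ccccc2)c1OCc1ccccc1 | intermediate (not isolated)
14 | 2-[2,3-bis(benzyloxy)-5-bromophenyl]-5-(benzyloxy)-3-[(triisopropylsilyl)oxy]phenol | Oc1cc(OCc2ccccc2)cc(O[Si](C(C)C)(C(C)C)C(C)C)c1-c1cc(Br)cc(OCc2ccccc2)c1OCc1ccccc1 | intermediate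
15 | 6-[2,3-bis(benzyloxy)-5-bromophenyl]-3-(benzyloxy)-2-(hydroxymethyl)-5-[(triisopropylsilyl)oxy]phenol | OCc1c(O)c(-c2cc(Br)cc(OCc3ccccc3)c2OCc2ccccc2)c(O[Si](C(C)C)(C(C)C)C(C)C)cc1OCc1ccccc1 | intermediate (not isolated)
16 | 3-[2,3-bis(benzyloxy)-5-bromophenyl]-6-(benzyloxy)-2-hydroxy-4-[(triisopropylsilyl)oxy]benzaldehyde | O=Cc1c(O)c(-c2cc(Br)cc(OCc3ccccc3)c2OCc2ccccc2)c(O[Si](C(C)C)(C(C)C)C(C)C)cc1OCc1ccccc1 | intermediate
17 | 1-(benzyloxy)-4-ethynylbenzene | C#Cc1ccc(OCc2ccccc2)cc1 | starting material
18 | lithium [4-(benzyloxy)phenyl]acetylide | [Li]C#Cc1ccc(OCc2ccccc2)cc1 | intermediate (not isolated)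
19 | 6-[2,3-bis(benzyloxy)-5-bromophenyl]-3-(benzyloxy)-2-{3-[4-(benzyloxy)phenyl]-1-hydroxyprop-2-yn-1-yl}-5-[(triisopropylsilyl)oxy]phenol (racemic) | OC(C#Cc1ccc(OCc2ccccc2)cc1)c1c(O)c(-c2cc(Br)cc(OCc3ccccc3)c2OCc2ccccc2)c(O[Si](C(C)C)(C(C)C)C(C)C)cc1OCc1ccccc1 | intermediate
20 | 1-{3-[2,3-bis(benzyloxy)-5-bromophenyl]-6-(benzyloxy)-2-hydroxy-4-[(triisopropylsilyl)oxy]phenyl}-3-[4-(benzyloxy)phenyl]prop-2-yn-1-one | O=C(C#Cc1ccc(OCc2ccccc2)cc1)c1c(O)c(-c2cc(Br)cc(OCc3ccccc3)c2OCc2ccccc2)c(O[Si](C(C)C)(C(C)C)C(C)C)cc1OCc1ccccc1 | intermediate (not isolated)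
21 | 8-[2,3-bis(benzyloxy)-5-bromophenyl]-5-(benzyloxy)-2-[4-(benzyloxy)phenyl]-7-[(triisopropylsilyl)oxy]-4H-chromen-4-one | O=c1cc(-c2ccc(OCc3ccccc3)cc2)oc2c(-c3cc(Br)cc(OCc4ccccc4)c3OCc3ccccc3)c(O[Si](C(C)C)(C(C)C)C(C)C)cc(OCc3ccccc3)c12 | intermediate
22 | cesium 8-[2,3-bis(benzyloxy)-5-bromophenyl]-5-(benzyloxy)-2-[4-(benzyloxy)phenyl]-4-oxo-4H-chromen-7-olate | [Cs+].[O-]c1cc(OCc2ccccc2)c2c(=O)cc(-c3ccc(OCc4ccccc4)cc3)oc2c1-c1cc(Br)cc(OCc2ccccc2)c1OCc1ccccc1 | intermediate (not isolated)
23 | 8-[2,3-bis(benzyloxy)-5-bromophenyl]-5,7-bis(benzyloxy)-2-[4-(benzyloxy)phenyl]-4H-chromen-4-one | O=c1cc(-c2ccc(OCc3ccccc3)cc2)oc2c(-c3cc(Br)cc(OCc4ccccc4)c3OCc3ccccc3)c(OCc3ccccc3)cc(OCc3ccccc3)c12 | intermediate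
24 | 5,7-bis(benzyloxy)-2-[4-(benzyloxy)phenyl]-8-[2,3-bis(benzyloxy)-5-(4,4,5,5-tetramethyl-1,3,2-dioxaborolan-2-yl)phenyl]-4H-chromen-4-one | CC1(C)OB(c2cc(OCc3ccccc3)c(OCc3ccccc3)c(-c3c(OCc4ccccc4)cc(OCc4ccccc4)c4c(=O)cc(-c5ccc(OCc6ccccc6)cc5)oc34)c2)OC1(C)C | intermediate
25 | {3,4-bis(benzyloxy)-5-[5,7-bis(benzyloxy)-2-(4-(benzyloxy)phenyl)-4-oxo-4H-chromen-8-yl]phenyl}boronic acid | OB(O)c1cc(OCc2ccccc2)c(OCc2ccccc2)c(-c2c(OCc3ccccc3)cc(OCc3ccccc3)c3c(=O)cc(-c4ccc(OCc5ccccc5)cc4)oc23)c1 | intermediate
26 | 1-(2,4,6-trihydroxyphenyl)ethan-1-one | CC(=O)c1c(O)cc(O)cc1O | starting material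
27 | 1-[2,4-bis(benzyloxy)-6-hydroxyphenyl]ethan-1-one | CC(=O)c1c(O)cc(OCc2ccccc2)cc1OCc1ccccc1 | intermediate
28 | (2E)-1-[2,4-bis(benzyloxy)-6-hydroxyphenyl]-3-(dimethylamino)prop-2-en-1-one | CN(C)/C=C/C(=O)c1c(O)cc(OCc2ccccc2)cc1OCc1ccccc1 | intermediate (not isolated)
29 | 5,7-bis(benzyloxy)-4H-chromen-4-one | O=c1ccoc2cc(OCc3ccccc3)cc(OCc3ccccc3)c12 | intermediate
30 | (2S)-5,7-bis(benzyloxy)-2-{3,4-bis(benzyloxy)-5-[5,7-bis(benzyloxy)-2-(4-(benzyloxy)phenyl)-4-oxo-4H-chromen-8-yl]phenyl}-2,3-dihydro-4H-chromen-4-one | O=C1C[C@@H](c2cc(OCc3ccccc3)c(OCc3ccccc3)c(-c3c(OCc4ccccc4)cc(OCc4ccccc4)c4c(=O)cc(-c5ccc(OCc6ccccc6)cc5)oc34)c2)Oc2cc(OCc3ccccc3)cc(OCc3ccccc3)c21 | intermediate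
31 | (2S)-2-{3,4-dihydroxy-5-[5,7-dihydroxy-2-(4-hydroxyphenyl)-4-oxo-4H-chromen-8-yl]phenyl}-5,7-dihydroxy-2,3-dihydro-4H-chromen-4-one | O=C1C[C@@H](c2cc(O)c(O)c(-c3c(O)cc(O)c4c(=O)cc(-c5ccc(O)cc5)oc34)c2)Oc2cc(O)cc(O)c21 | target

## Step count and least certain steps

Total: 16 steps. Longest linear sequence: 13 steps (steps 1–4, 6–12, 15, 16).

**Step 6 (key step).** The vinylogous ester 9 may open sluggishly, so that ketene 10 forms only at temperatures where 7 rearranges by silyl shift. Dimerisation of 10, or acylation of the new phenol by a second ketene, may outrun the [2+2] addition to the hindered ortho-benzyloxy aryl alkyne.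
Fallback (sets out from 3 and 27, returns at 23): the biaryl bond would be made by cross-coupling.
- Pinnick oxidation of 3 would give 2,3-bis(benzyloxy)-5-bromobenzoic acid F1.
- Metal-free iododecarboxylation (I2, K3PO4, MeCN, heat), which ortho-alkoxybenzoic acids undergo, would give 1,2-bis(benzyloxy)-5-bromo-3-iodobenzene F2.
- Iodine–magnesium exchange with i-PrMgCl·LiCl, which leaves the bromide alone, and quenching with 2-isopropoxy-4,4,5,5-tetramethyl-1,3,2-dioxaborolane would give 2-[2,3-bis(benzyloxy)-5-bromophenyl]-4,4,5,5-tetramethyl-1,3,2-dioxaborolane F3.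
- Iodination of 27 with N-iodosuccinimide ortho to the free hydroxyl would give 1-[4,6-bis(benzyloxy)-2-hydroxy-3-iodophenyl]ethan-1-one F4.
- C-Acylation of its lithium polyanion (LiN(SiMe3)2) with 4-(benzyloxy)benzoyl chloride would give 1-[4,6-bis(benzyloxy)-2-hydroxy-3-iodophenyl]-3-[4-(benzyloxy)phenyl]propane-1,3-dione F5.
- Acid-catalysed cyclodehydration would give 5,7-bis(benzyloxy)-2-[4-(benzyloxy)phenyl]-8-iodo-4H-chromen-4-one F6.
- Suzuki–Miyaura coupling of F6 with F3 (Pd(OAc)2, SPhos, K3PO4), in which the iodide reacts before the bromide, would give 23.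

This route is longer and couples at the hindered carbon, which is why it is only the reserve.

**Step 5.** Acid may hydrolyse or polymerise the strained vinylogous ester faster than the alkoxy groups exchange, and the exchange may stall at equilibrium.
Fallback (from 8, returns at 9): hydrolysis of 8 with cold dilute HCl would give cyclobutane-1,3-dione F7, a vinylogous acid, which would be O-benzylated under Mitsunobu conditions (BnOH, PPh3, diisopropyl azodicarboxylate) to 9.

**Step 8.** Addition to an aldehyde deactivated by the ortho phenoxide and two further oxygens may be slow, and the doubly activated carbinol may ionise to an ortho-quinone methide on work-up or chromatography.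
Fallback (from 16, returns at 21): formyl C–H annulation under trivalent rhodium catalysis ([Cp*RhCl2]2, AgSbF6, 1,2-dichloroethane, heat) with dimethylsulfoxonium 2-[4-(benzyloxy)phenyl]-2-oxoethylide F8, made from 4-(benzyloxy)benzoyl chloride and dimethylsulfoxonium methylide. This would give 21 directly and replace steps 8 and 9.

**Step 15.** Insertion into the electron-rich chromone may be slower than protodeboronation of 25, facial selectivity may be insufficient, and reversible ring opening may erode the enantiomeric purity.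
Fallback (from 25 and 29, returns at 30): non-selective conjugate arylation with an achiral cationic divalent palladium catalyst (Pd(OCOCF3)2, 2,2′-bipyridine, aqueous solvent) would give the racemic heptabenzyl flavanone F9, which would be resolved by preparative chromatography on a chiral stationary phase to give 30.

**Step 16.** Over-reduction (saturation of the flavone C2=C3 bond, hydrogenolysis of the flavanone C2–O1 bond), stalling at partly debenzylated material of poor solubility and air oxidation of the catechol are the likely failures.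
Fallback (from 30, returns at 31): non-reductive debenzylation with BCl3 and pentamethylbenzene as cation scavenger in CH2Cl2 at −78 °C; no new compound is formed on the way.

## Further compounds

F1 | step 6 | 2,3-bis(benzyloxy)-5-bromobenzoic acid | OC(=O)c1cc(Br)cc(OCc2ccccc2)c1OCc1ccccc1
F2 | step 6 | 1,2-bis(benzyloxy)-5-bromo-3-iodobenzene | Ic1cc(Br)cc(OCc2ccccc2)c1OCc1ccccc1
F3 | step 6 | 2-[2,3-bis(benzyloxy)-5-bromophenyl]-4,4,5,5-tetramethyl-1,3,2-dioxaborolane | CC1(C)OB(c2cc(Br)cc(OCc3ccccc3)c2OCc2ccccc2)OC1(C)C
F4 | step 6 | 1-[4,6-bis(benzyloxy)-2-hydroxy-3-iodophenyl]ethan-1-one | CC(=O)c1c(O)c(I)c(OCc2ccccc2)cc1OCc1ccccc1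
F5 | step 6 | 1-[4,6-bis(benzyloxy)-2-hydroxy-3-iodophenyl]-3-[4-(benzyloxy)phenyl]propane-1,3-dione | O=C(CC(=O)c1ccc(OCc2ccccc2)cc1)c1c(O)c(I)c(OCc2ccccc2)cc1OCc1ccccc1
F6 | step 6 | 5,7-bis(benzyloxy)-2-[4-(benzyloxy)phenyl]-8-iodo-4H-chromen-4-one | O=c1cc(-c2ccc(OCc3ccccc3)cc2)oc2c(I)c(OCc3ccccc3)cc(OCc3ccccc3)c12
F7 | step 5 | cyclobutane-1,3-dione | O=C1CC(=O)C1
F8 | step 8 | dimethylsulfoxonium 2-[4-(benzyloxy)phenyl]-2-oxoethylide | CS(C)(=O)=CC(=O)c1ccc(OCc2ccccc2)cc1
F9 | step 15 | racemic 5,7-bis(benzyloxy)-2-{3,4-bis(benzyloxy)-5-[5,7-bis(benzyloxy)-2-(4-(benzyloxy)phenyl)-4-oxo-4H-chromen-8-yl]phenyl}-2,3-dihydro-4H-chromen-4-one | O=C1CC(c2cc(OCc3ccccc3)c(OCc3ccccc3)c(-c3c(OCc4ccccc4)cc(OCc4ccccc4)c4c(=O)cc(-c5ccc(OCc6ccccc6)cc5)oc34)c2)Oc2cc(OCc3ccccc3)cc(OCc3ccccc3)c21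
F0 | step 16 | none | none
A1 | alternative 1 | 3,5-bis(benzyloxy)-2-[2,3-bis(benzyloxy)-5-(1,3-dioxolan-2-yl)phenyl]-6-[(triphenylphosphoranylidene)acetyl]phenyl 4-(benzyloxy)benzoate | O=C(C=P(c1ccccc1)(c1ccccc1)c1ccccc1)c1c(OC(=O)c2ccc(OCc3ccccc3)cc2)c(-c2cc(C3OCCO3)cc(OCc3ccccc3)c2OCc2ccccc2)c(OCc2ccccc2)cc1OCc1ccccc1
A2 | alternative 1 | 8-[2,3-bis(benzyloxy)-5-(1,3-dioxolan-2-yl)phenyl]-5,7-bis(benzyloxy)-2-[4-(benzyloxy)phenyl]-4H-chromen-4-one | O=c1cc(-c2ccc(OCc3ccccc3)cc2)oc2c(-c3cc(C4OCCO4)cc(OCc4ccccc4)c3OCc3ccccc3)c(OCc3ccccc3)cc(OCc3ccccc3)c12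
A3 | alternative 2 | (3S)-3-[3,5-bis(benzyloxy)phenoxy]-3-{3,4-bis[(benzyloxycarbonyl)oxy]-5-[5,7-bis(benzyloxy)-2-(4-(benzyloxy)phenyl)-4-oxo-4H-chromen-8-yl]phenyl}propanoic acid | OC(=O)C[C@@H](c1cc(OC(=O)OCc2ccccc2)c(OC(=O)OCc2ccccc2)c(-c2c(OCc3ccccc3)cc(OCc3ccccc3)c3c(=O)cc(-c4ccc(OCc5ccccc5)cc4)oc23)c1)Oc1cc(OCc2ccccc2)cc(OCc2ccccc2)c1
A4 | alternative 2 | (2S)-5,7-bis(benzyloxy)-2-{3,4-bis[(benzyloxycarbonyl)oxy]-5-[5,7-bis(benzyloxy)-2-(4-(benzyloxy)phenyl)-4-oxo-4H-chromen-8-yl]phenyl}-2,3-dihydro-4H-chromen-4-one | O=C1C[C@@H](c2cc(OC(=O)OCc3ccccc3)c(OC(=O)OCc3ccccc3)c(-c3c(OCc4ccccc4)cc(OCc4ccccc4)c4c(=O)cc(-c5ccc(OCc6ccccc6)cc5)oc34)c2)Oc2cc(OCc3ccccc3)cc(OCc3ccccc3)c21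
A5 | alternative 3 | 3-[2,3-bis(benzyloxy)-5-chlorophenyl]-4,6-bis(benzyloxy)-2-hydroxybenzaldehyde | O=Cc1c(O)c(-c2cc(Cl)cc(OCc3ccccc3)c2OCc2ccccc2)c(OCc2ccccc2)cc1OCc1ccccc1
A6 | alternative 3 | dimethylsulfoxonium 2-[4-(benzyloxy)phenyl]-2-oxoethylide (the same compound as F8) | CS(C)(=O)=CC(=O)c1ccc(OCc2ccccc2)cc1
A7 | alternative 3 | 8-[2,3-bis(benzyloxy)-5-chlorophenyl]-5,7-bis(benzyloxy)-2-[4-(benzyloxy)phenyl]-4H-chromen-4-one | O=c1cc(-c2ccc(OCc3ccccc3)cc2)oc2c(-c3cc(Cl)cc(OCc4ccccc4)c3OCc3ccccc3)c(OCc3ccccc3)cc(OCc3ccccc3)c12
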